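The data come from a simulation on assumed constants; noise was put on by code.

Watch the target.

| setting | winter | autumn | theta | beta |
|---|---|---|---|---|
| substrate | 1 M | 1.5 M | 2.0 M | 2.0 M |
| temperature | 75 °C | 88 °C | 95 °C | 80 °C |
| remark | run made earlier | run made earlier |  |  |
| time |  |  | 10 d | 10 d |

| run | time / d | substrate / % | intermediate A / % | target / % | intermediate B / % |
|---|---|---|---|---|---|
| winter | 1.67 | 56.6 | 11.2 | 1.8 | 30.8 |
| winter | 3.00 | 34.8 | 12.7 | 4.5 | 46.7 |
| winter | 5.00 | 18.0 | 11.4 | 9.0 | 61.7 |
| winter | 6.00 | 12.6 | 11.5 | 10.9 | 64.3 |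
| winter | 8.00 | 6.1 | 11.4 | 13.3 | 67.4 |
| winter | 10.0 | 2.9 | 10.5 | 17.8 | 68.2 |
| autumn | 0.625 | 41.6 | 8.1 | 3.4 | 48.9 |
| autumn | 2.08 | 5.9 | 8.1 | 10.8 | 75.6 |
| autumn | 4.00 | 0.3 | 7.3 | 20.7 | 71.2 |
| autumn | 5.00 | 0 | 6.2 | 24.8 | 68.0 |
| autumn | 8.00 | 0 | 5.8 | 37.2 | 56.8 |
| autumn | 10.0 | 0.1 | 5.3 | 44.1 | 49.8 |

(readings scatter by 0.5 percentage points)



- which of these there is most of at the end, counted by the substrate in it, theta (intermediate B / intermediate A / substrate / target)
- which of these there is most of at the end, counted by the substrate in it, beta (intermediate B / intermediate A / substrate / target)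
- amount of the one of these that there is most of at the end, in percent of the substrate charged, theta
- amount of the one of these that there is most of at the end, in percent of the substrate charged, beta

Both new flasks ask what stands after 10 d, so I began with the substrate. It fell first order, and I read 0.352 d⁻¹ in winter and 1.34 d⁻¹ in autumn. Late in both runs intermediate A and intermediate B kept a roughly steady ratio, so I treated them as one pool (a pre-equilibrium) leaking into target. Target gained per day, over the mean amount standing in that pool, I called the leak constant: 0.0232 d⁻¹ in winter, and 0.0606 d⁻¹ in autumn. In winter this constant read smaller than the substrate's, and in autumn too.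

I carried both constants by Arrhenius. Theta got substrate 2.65 d⁻¹ and leak 0.0988 d⁻¹. Beta got 0.596 d⁻¹ and 0.0338 d⁻¹. Integrating the two first-order steps in closed form, with k for substrate and λ for leak, gives target = one minus (k·exp(−λt) − λ·exp(−kt))/(k − λ). So I reckoned target 61.3% in theta, more than the remainder. In beta I reckoned target 24.4%. With winter's last ratio of intermediate A to intermediate B, 0.154, that left intermediate B at 65.5%, more than target.

The forecast said target at 65% for theta, its “pool drains at about 0.11/d, leaving about 35%”, and intermediate B at 65% for beta. For theta my figure stood lower than its own.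

The flasks gave target at 63.0% in theta and intermediate B at 64.8% in beta.

    substrate → intermediate A (k = 1.90 × 10⁻⁴ min⁻¹, Ea = 118 kJ mol⁻¹)
    substrate → intermediate B (k = 2.30 × 10⁻⁴ min⁻¹, Ea = 112 kJ mol⁻¹)
    intermediate A → target (k = 1.90 × 10⁻⁴ min⁻¹, Ea = 110 kJ mol⁻¹)
    intermediate B ⇌ intermediate A (K = 0.150, k = 1.90 × 10⁻⁴ min⁻¹, Ea = 128 kJ mol⁻¹, ΔH = −35.0 kJ mol⁻¹)
    (constants at 80 °C)

In theta substrate stood at 0% by 5.00 d. From then to 10.0 d target rose from 38.9% to 63.0% while intermediate B fell from 56.3% to 34.1%. Read the same way, theta's leak constant was 0.0983 d⁻¹, against my 0.0988 d⁻¹.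

For a repeat of beta at 55 °C, the leak 0.00456 d⁻¹ and substrate constant 0.0365 d⁻¹ gave target 0.728%. The computed flask stood at 0.834%.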